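Ring B of the target (C5–C10), with C12 on C8, the C7=C8 alkene and oxygen on C9, is the ring of (R)-carvone. The key step exploits that C4 of ring A, a gem-dimethyl carbon bonded to C5, is carvone's isopropenyl group plus one hydrogen atom. The route therefore rests on cutting C3–C4. The precursor is carvone bearing at C10 a methyl group cis and an acryloyl group (C1–C3) trans to the isopropenyl group. Hydrogen-atom transfer generates the tertiary C4 radical, which closes onto the vinyl ketone terminus C3. One operation delivers ring A, the C4 quaternary carbon and the trans-fused 1,9-dione. The remaining steps adjust oxygenation and add C11.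

Key step: step 4

Remark on the chemistry: drimane numbering is used throughout and α means the face opposite the C10 methyl group; the target SMILES is read as the 1β,6α-diacetate with 9α-OH, 5α-H and 10β-CH3.

Step 1
Reactants: 1 (R)-carvone; 2 iodomethane
Product: 4 (5R,6S)-6-methylcarvone (methyl on C10 mainly trans to the isopropenyl group), via lithium dienolate 3 (not isolated)
Conditions: LiN(iPr)2 (1.05 equiv), THF, −78 °C; MeI, −78 → 0 °C
Reagents that add atoms: iodomethane (2), CI
Why: Kinetic deprotonation at the only α′ position (C10) gives the cross-conjugated lithium dienolate, whose C-alkylation with iodomethane (enolate alkylation) takes place mainly anti to the isopropenyl group, and the configuration of this new C10 centre does not matter because step 2 makes C10 planar again.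

Step 2
Reactants: 4 6-methylcarvone; 5 acrolein
Product: 7 6-(1-hydroxyprop-2-enyl)-6-methylcarvone (C10 methyl cis and carbinol arm trans to the isopropenyl group; both carbinol epimers), via lithium dienolate 6 (not isolated)
Conditions: LiN(iPr)2 (1.1 equiv), THF, −78 → −20 → −78 °C; acrolein, −78 °C; AcOH quench at −78 °C
Reagents that add atoms: acrolein (5), C=CC=O
Why: Directed lithium aldol addition: in the tetrasubstituted dienolate the isopropenyl group turns pseudoaxial to avoid the C10 methyl group and shields its own face, so acrolein is attacked in the 1,2 sense from the opposite face, which sets the C10 quaternary centre as in the familiar second alkylation of 6-alkylcarvones, while the carbinol centre is left as a mixture that step 3 erases.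

Step 3
Reactants: 7 6-(1-hydroxyprop-2-enyl)-6-methylcarvone
Product: 8 6-acryloyl-6-methylcarvone (C10 methyl cis to the isopropenyl group)
Conditions: Dess–Martin periodinane, CH2Cl2, 0 °C → rt
Reagents that add atoms: none
Why: Dess–Martin oxidation of a secondary allylic alcohol runs without base, so retro-aldol cleavage of the crowded aldol is avoided, C10 has no hydrogen and cannot epimerise, and the sensitive vinyl ketone is taken into step 4 without storage.

Step 4
Reactants: 8 6-acryloyl-6-methylcarvone
Product: 9 trans-fused 11-nordrim-7-ene-1,9-dione (5α-H; 10β-CH3; C4 gem-dimethyl; C12 methyl on C8)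
Conditions: Fe(acac)3 (0.3 equiv), PhSiH3 (2.5 equiv), degassed EtOH (0.02 M), 60 °C
Reagents that add atoms: none
Why: An iron hydride formed from Fe(acac)3 and PhSiH3 transfers a hydrogen atom to the CH2 terminus of the isopropenyl group and leaves the nucleophilic tertiary radical at C4, which adds to C3, the unsubstituted β-carbon of the vinyl ketone, after which the α-keto radical at C2 is reduced by divalent iron to the enolate and protonated by ethanol. The closest known reaction type is the iron-catalysed reductive olefin coupling (a Giese addition started by hydrogen-atom transfer), whose intramolecular variants are established for building quaternary carbons. Ring A closes in the 6-endo-trig mode, because both alkene carbons C2 and C3 end up inside the ring, whereas 5-exo attack at C2 is polarity-mismatched and would leave a primary radical. No stereocentre is created, since C4 carries two methyl groups and the trans ring fusion is inherited from C5 and C10, whose reacting arms are trans-diequatorial on ring B. The step needs hydrogen-atom transfer to the isopropenyl group alone, and this is secured because it is the only electron-rich 1,1-disubstituted alkene, C7=C8 and C2=C3 both being electron-poor enone alkenes. Dilution, exclusion of oxygen and the proximity of the two vicinal equatorial arms should let ring closure outrun quenching of the radical.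

Step 5
Reactants: 9 11-nordrim-7-ene-1,9-dione
Product: 10 1β-hydroxy-11-nordrim-7-en-9-one
Conditions: NaBH4 (0.5 equiv), MeOH/CH2Cl2, −78 → −40 °C
Reagents that add atoms: none
Why: Chemoselective borohydride reduction of a saturated ketone beside an enone, as with the Wieland–Miescher ketone: the C1 carbonyl reacts before the conjugated C9 carbonyl, and hydride enters axially from the α face, away from the axial C10 methyl group, to set the equatorial 1β-alcohol.

Step 6
Reactants: 10 1β-hydroxy-11-nordrim-7-en-9-one
Product: 11 1β,9-bis(triethylsilyloxy)-11-nordrima-6,8-diene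
Conditions: Et3SiOTf (3 equiv), Et3N (5 equiv), CH2Cl2, 0 °C → rt
Reagents that add atoms: triethylsilyl trifluoromethanesulfonate, CC[Si](CC)(CC)OS(=O)(=O)C(F)(F)F
Why: Soft enolisation with a silyl triflate and an amine: C10 bears no hydrogen and C1 is no longer a ketone, so the O-silylated enone can only lose a γ-proton from C6 to give the linear dienol silyl ether, while the C1 hydroxyl is silylated at the same time and thereby guarded against retro-aldol cleavage.

Step 7
Reactants: 11 1β,9-bis(triethylsilyloxy)-11-nordrima-6,8-diene
Product: 13 1β,6α-dihydroxy-11-nordrim-7-en-9-one, via mono-TES hydroxy enone 12 (not isolated)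
Conditions: mCPBA (1.1 equiv), CH2Cl2/hexane, −20 °C; then 1 M aq. HCl, THF, 0 °C → rt
Reagents that add atoms: 3-chloroperoxybenzoic acid (mCPBA), OOC(=O)c1cccc(Cl)c1
Why: Vinylogous Rubottom oxidation: the peracid delivers oxygen to the less hindered, electron-rich C6=C7 bond rather than to the tetrasubstituted C8=C9 bond, it does so from the α face because the β face of C6 is closed by the axial methyl groups on C4 and C10, collapse with loss of the C9 silyl group restores the enone with a 6α-hydroxyl, and dilute acid then frees the C1 hydroxyl.

Step 8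
Reactants: 13 1β,6α-dihydroxy-11-nordrim-7-en-9-one
Product: 14 1β,6α-diacetoxy-11-nordrim-7-en-9-one
Conditions: Ac2O, pyridine, DMAP (cat.), rt
Reagents that add atoms: acetic anhydride, CC(=O)OC(C)=O
Why: DMAP-catalysed acylation esterifies both secondary alcohols with retention at C1 and C6, and the quaternary C10 rules out β-elimination of the C1 acetate.

Step 9
Reactants: 14 1β,6α-diacetoxy-11-nordrim-7-en-9-one
Product: 15 1β,6α-diacetoxydrima-7,9(11)-diene
Conditions: Zn, CH2Br2, TiCl4, THF, −40 → 5 °C (aged slurry); then 14, CH2Cl2, 0 °C → rt
Reagents that add atoms: dibromomethane, BrCBr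
Why: Takai–Lombardo methylenation: the non-basic gem-dimetallic reagent converts ketones, including crowded and base-sensitive ones, into methylene groups while leaving acetate esters alone, and it avoids the deprotonation at C6 and the ester attack that a phosphorus ylide would risk.

Step 10
Reactants: 15 1β,6α-diacetoxydrima-7,9(11)-diene
Product: 16 1β,6α-diacetoxydrim-7-ene-9α,11-diol
Conditions: OsO4 (10 mol %), NMO, acetone/H2O, 0 °C → rt
Reagents that add atoms: N-methylmorpholine N-oxide, C[N+]1([O-])CCOCC1; water, O; the oxygen is relayed through OsO4, O=[Os](=O)(=O)=O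
Why: Upjohn dihydroxylation: the osmium reagent should take the exocyclic C9=C11 bond rather than C7=C8, which is trisubstituted and deactivated by the allylic C6 acetate, and it approaches from the α face opposite the adjacent axial C10 methyl group, which sets the axial 9α-hydroxyl and places C11 β (equatorial).

Step 11
Reactants: 16 1β,6α-diacetoxydrim-7-ene-9α,11-diol
Product: 18 1β,6α-diacetoxydrim-7-ene-9α,11,12-triol, via enal 17 (not isolated)
Conditions: SeO2 (20 mol %), t-BuOOH, CH2Cl2, rt → 40 °C; then crude, NaBH4, MeOH, 0 °C
Reagents that add atoms: tert-butyl hydroperoxide, CC(C)(C)OO; the oxygen is relayed through SeO2, O=[Se]=O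
Why: Riley allylic oxidation in its catalytic hydroperoxide variant (ene reaction, then [2,3]-sigmatropic shift): selenium binds C7 and the hydrogen is taken at the more substituted terminus C8, whose only allylic C–H bonds are those of C12 because C9 is fully substituted, as in the known oxidation of prenyl acetate, and borohydride returns the fraction that runs on to enal 17 to triol 18.

Step 12
Reactants: 18 1β,6α-diacetoxydrim-7-ene-9α,11,12-triol
Product: 19 1β,6α-diacetoxy-9α-hydroxydrim-7-ene-11,12-dial
Conditions: (COCl)2, DMSO, CH2Cl2, −78 °C; Et3N, −78 → −20 °C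
Reagents that add atoms: none
Why: Double Swern oxidation: both primary carbinols are turned into alkoxysulfonium salts before the base is added, so no free hydroxy aldehyde can close to a lactol and be over-oxidised to the lactone, the tertiary 9α-hydroxyl cannot be oxidised, and the acetates and all five stereocentres are left untouched.

Compound list
1 | (R)-carvone | O=C1C(C)=CC[C@@H](C(C)=C)C1 | starting material
2 | iodomethane | CI | starting material
3 | lithium cross-conjugated dienolate of 1 (not isolated) | [Li]OC1=C[C@H](C(C)=C)CC=C1C | intermediate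
4 | (5R,6S)-6-methylcarvone (major epimer drawn; C10 centre erased in step 2) | C1C=C(C)C(=O)[C@@H](C)[C@@H]1C(C)=C | intermediate
5 | acrolein | C=CC=O | starting material
6 | lithium dienolate of 4 (not isolated) | [Li]OC1=C(C)[C@H](C(C)=C)CC=C1C | intermediate
7 | 6-(1-hydroxyprop-2-enyl)-6-methylcarvone (carbinol centre: both epimers, erased in step 3) | C1C=C(C)C(=O)[C@@](C)(C(O)C=C)[C@@H]1C(C)=C | intermediate
8 | 6-acryloyl-6-methylcarvone (C10 methyl cis to isopropenyl) | C1C=C(C)C(=O)[C@@](C)(C(=O)C=C)[C@@H]1C(C)=C | intermediate
9 | trans-fused 11-nordrim-7-ene-1,9-dione | C1C=C(C)C(=O)[C@@]2(C)C(=O)CCC(C)(C)[C@H]12 | intermediate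
10 | 1β-hydroxy-11-nordrim-7-en-9-one | C1C=C(C)C(=O)[C@@]2(C)[C@H](O)CCC(C)(C)[C@H]12 | intermediate
11 | 1β,9-bis(triethylsilyloxy)-11-nordrima-6,8-diene | C1=CC(C)=C(O[Si](CC)(CC)CC)[C@@]2(C)[C@H](O[Si](CC)(CC)CC)CCC(C)(C)[C@H]12 | intermediate
12 | 6α-hydroxy-1β-triethylsilyloxy-11-nordrim-7-en-9-one (not isolated) | O[C@H]1C=C(C)C(=O)[C@@]2(C)[C@H](O[Si](CC)(CC)CC)CCC(C)(C)[C@H]12 | intermediate
13 | 1β,6α-dihydroxy-11-nordrim-7-en-9-one | O[C@H]1C=C(C)C(=O)[C@@]2(C)[C@H](O)CCC(C)(C)[C@H]12 | intermediate
14 | 1β,6α-diacetoxy-11-nordrim-7-en-9-one | CC(=O)O[C@H]1C=C(C)C(=O)[C@@]2(C)[C@H](OC(C)=O)CCC(C)(C)[C@H]12 | intermediate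
15 | 1β,6α-diacetoxydrima-7,9(11)-diene | CC(=O)O[C@H]1C=C(C)C(=C)[C@@]2(C)[C@H](OC(C)=O)CCC(C)(C)[C@H]12 | intermediate
16 | 1β,6α-diacetoxydrim-7-ene-9α,11-diol | CC(=O)O[C@H]1C=C(C)[C@](O)(CO)[C@@]2(C)[C@H](OC(C)=O)CCC(C)(C)[C@H]12 | intermediate
17 | 1β,6α-diacetoxy-9α,11-dihydroxydrim-7-en-12-al (not isolated) | CC(=O)O[C@H]1C=C(C=O)[C@](O)(CO)[C@@]2(C)[C@H](OC(C)=O)CCC(C)(C)[C@H]12 | intermediate
18 | 1β,6α-diacetoxydrim-7-ene-9α,11,12-triol | CC(=O)O[C@H]1C=C(CO)[C@](O)(CO)[C@@]2(C)[C@H](OC(C)=O)CCC(C)(C)[C@H]12 | intermediate
19 | 1β,6α-diacetoxy-9α-hydroxydrim-7-ene-11,12-dial | CC(=O)O[C@H]1C=C(C=O)[C@](O)(C=O)[C@@]2(C)[C@H](OC(C)=O)CCC(C)(C)[C@H]12 | target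

Total step count: 12. Longest linear sequence: 12 steps from (R)-carvone.

Steps most likely to fail

Step 4. The C4 radical may receive a second hydrogen atom before it closes. The iron hydride and the alcohol solvent may also consume the vinyl ketone by reduction, oxa-Michael addition or oligomerisation. The fallback sets out from 8 and comes back at 9, and it makes the same radical by halogen abstraction instead of hydrogen-atom transfer. HBr in AcOH at 0 °C should add in the Markovnikov sense to the isopropenyl group and in the conjugate sense to the vinyl ketone, giving the dibromide F1. Et3N in CH2Cl2 at 0 °C removes HBr only from the β-bromo ketone (E1cB) and gives the tertiary bromide F2 with the vinyl ketone restored. Slow addition of Bu3SnH with Et3B and air in toluene at room temperature then runs a classical tin hydride Giese cyclisation to 9.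

Step 9. Addition to the C9 carbonyl may be too slow, since it is flanked by the quaternary C10 and the C8 methyl group and faces the 1β-acetate. The Lewis-acidic, zinc-containing medium may also ionise or reductively remove the C6 acetate. The fallback sets out from 13 and comes back at 15, and it replaces direct methylenation by addition and elimination in a silyl-protected series.
- Et3SiCl and imidazole in DMF give the bis(triethylsilyl) ether F3.
- Me3SiCH2Li, premixed with CeCl3 in THF at −78 °C, adds to C9 from the α face to give the β-hydroxysilane F4.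
- KH in THF triggers the Peterson elimination to the silylated diene F5.
- Bu4NF frees the diene diol F6.
- Ac2O, pyridine and DMAP give 15.

Step 11. The ene reaction may be sluggish on an alkene deactivated by allylic C–O bonds on both sides. Binding of selenium to the 1,2-diol or acetyl migration during long reaction times may erode the material. The fallback sets out from 16 and comes back at 17, and it replaces the pericyclic oxidation by radical halogenation and substitution.
- 2,2-Dimethoxypropane with pyridinium tosylate gives the acetonide F7.
- NBS and AIBN in PhCF3 at reflux (Wohl–Ziegler) should brominate the only accessible allylic position and give the C12 bromide F8.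
- N-Methylmorpholine N-oxide in MeCN (Kornblum-type oxidation of an allylic halide) gives the enal acetonide F9.
- Aqueous AcOH removes the acetonide to give 17, which NaBH4 reduces to 18 as in step 11.

Further compounds
F1 | step 4 | 6-(3-bromopropanoyl)-5-(2-bromopropan-2-yl)-2,6-dimethylcyclohex-2-enone (dibromide) | C1C=C(C)C(=O)[C@@](C)(C(=O)CCBr)[C@@H]1C(C)(C)Br
F2 | step 4 | 6-acryloyl-5-(2-bromopropan-2-yl)-2,6-dimethylcyclohex-2-enone (tertiary bromide) | C1C=C(C)C(=O)[C@@](C)(C(=O)C=C)[C@@H]1C(C)(C)Br
F3 | step 9 | 1β,6α-bis(triethylsilyloxy)-11-nordrim-7-en-9-one | CC[Si](CC)(CC)O[C@H]1C=C(C)C(=O)[C@@]2(C)[C@H](O[Si](CC)(CC)CC)CCC(C)(C)[C@H]12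
F4 | step 9 | 1β,6α-bis(triethylsilyloxy)-11-trimethylsilyl-9-epi-drim-7-en-9β-ol (β-hydroxysilane) | CC[Si](CC)(CC)O[C@H]1C=C(C)[C@@](O)(C[Si](C)(C)C)[C@@]2(C)[C@H](O[Si](CC)(CC)CC)CCC(C)(C)[C@H]12
F5 | step 9 | 1β,6α-bis(triethylsilyloxy)drima-7,9(11)-diene | CC[Si](CC)(CC)O[C@H]1C=C(C)C(=C)[C@@]2(C)[C@H](O[Si](CC)(CC)CC)CCC(C)(C)[C@H]12
F6 | step 9 | drima-7,9(11)-diene-1β,6α-diol | O[C@H]1C=C(C)C(=C)[C@@]2(C)[C@H](O)CCC(C)(C)[C@H]12
F7 | step 11 | 1β,6α-diacetoxydrim-7-ene-9α,11-diol acetonide | CC(=O)O[C@H]1C=C(C)[C@]3(COC(C)(C)O3)[C@@]2(C)[C@H](OC(C)=O)CCC(C)(C)[C@H]12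
F8 | step 11 | 12-bromo-1β,6α-diacetoxydrim-7-ene-9α,11-diol acetonide | CC(=O)O[C@H]1C=C(CBr)[C@]3(COC(C)(C)O3)[C@@]2(C)[C@H](OC(C)=O)CCC(C)(C)[C@H]12
F9 | step 11 | 1β,6α-diacetoxy-9α,11-dihydroxydrim-7-en-12-al acetonide | CC(=O)O[C@H]1C=C(C=O)[C@]3(COC(C)(C)O3)[C@@]2(C)[C@H](OC(C)=O)CCC(C)(C)[C@H]12
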